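**Retrosynthetic overview**

1. Elaphopilosin B ⇒ cut the ArCH2–C(ring) bond: intermolecular Michael addition of the aromatic 4-O-methyl hexanoylphloroglucinol to an exo-methylene trione released from the Mannich base of the chiral dearomatised butanoyl fragment.
2. The dearomatised ring is the only ring built (the benzene ring is bought as phloroglucinol) ⇒ Dieckmann-type Claisen closure of an acyclic 3,5,7-triketo ester.
3. Triketo ester ⇒ C-acylation of the heptane-2,4-dione dianion by the imidazolide of a chiral 2-methyl-2-prenylmalonic half-ester.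
4. Quaternary stereocentre ⇒ asymmetric phase-transfer prenylation of a mixed tert-butyl/2,2-diphenylethyl methylmalonate; the two ester arms are then elaborated one at a time, so the centre stays defined.
5. Aromatic partner ⇒ Friedel–Crafts hexanoylation of phloroglucinol, then selective 4-O-methylation.

Assumption: the (S,S)-catalyst of step 3 gives the (S)-malonate 4, as for allylic and benzylic bromides in this substrate class; if the sense is opposite, the (R,R)-catalyst is used and nothing else changes.

**Route**

Step 1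
Reactants: 1 2,2,5-trimethyl-1,3-dioxane-4,6-dione (methyl Meldrum's acid)
Product: 2 3-tert-butoxy-2-methyl-3-oxopropanoic acid
Conditions: t-BuOH, reflux, 6 h
Reagents that add atoms: tert-butanol, CC(C)(C)O
Why: Thermal alcoholysis (acyl substitution) of the Meldrum's acid ring by tert-butanol expels acetone and gives the malonic half-ester; the α-carbon is enolisable, so no stereocentre is fixed yet.

Step 2
Reactants: 2 3-tert-butoxy-2-methyl-3-oxopropanoic acid
Product: 3 1-tert-butyl 3-(2,2-diphenylethyl) 2-methylpropanedioate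
Conditions: 2,2-diphenylethanol, DCC, 4-(dimethylamino)pyridine (10 mol%), CH2Cl2, 0 °C → rt
Reagents that add atoms: 2,2-diphenylethanol, OCC(c1ccccc1)c1ccccc1
Why: Steglich esterification of the free acid with a primary alcohol is routine and leaves the tert-butyl ester untouched, giving a malonate with two sterically different, orthogonally cleavable esters.

Step 3
Reactants: 3 1-tert-butyl 3-(2,2-diphenylethyl) 2-methylpropanedioate
Product: 4 1-tert-butyl 3-(2,2-diphenylethyl) (2S)-2-methyl-2-(3-methylbut-2-en-1-yl)propanedioate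
Conditions: prenyl bromide (5 equiv), (S,S)-3,4,5-trifluorophenyl-NAS bromide (N-spiro bis(binaphthyl)azepinium bromide, C56H34BrF6N, 5 mol%), 50% aq. KOH (5 equiv), toluene, −40 °C, 30 h
Reagents that add atoms: 1-bromo-3-methylbut-2-ene (prenyl bromide), CC(C)=CCBr
Why: Asymmetric phase-transfer alkylation, in which the chiral ammonium cation ion-pairs with the malonate enolate (its two ester groups differ strongly in size) and shields one face, so SN2 attack on prenyl bromide sets the quaternary (S)-centre, which cannot epimerise afterwards.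

Step 4
Reactants: 4 1-tert-butyl 3-(2,2-diphenylethyl) (2S)-2-methyl-2-(3-methylbut-2-en-1-yl)propanedioate
Product: 6 (2R)-3-(2,2-diphenylethoxy)-2-methyl-2-(3-methylbut-2-en-1-yl)-3-oxopropanoic acid, via trimethylsilyl ester 5 (not isolated)
Conditions: TMSOTf (2 equiv), 2,6-lutidine (3 equiv), CH2Cl2, 0 °C → rt; then 5% aq. citric acid
Reagents that add atoms: none
Why: Silyl-triflate-mediated tert-butyl ester cleavage (loss of isobutene from the silylated ester, then hydrolysis of the silyl ester) runs under lutidine buffering, so the primary ester and the acid-sensitive prenyl alkene survive and the quaternary centre is untouched (the descriptor changes from S to R only through CIP priorities).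

Step 5
Reactants: 6 (2R)-3-(2,2-diphenylethoxy)-2-methyl-2-(3-methylbut-2-en-1-yl)-3-oxopropanoic acid; 7 heptane-2,4-dione
Product: 9 2,2-diphenylethyl (2R)-2-methyl-2-(3-methylbut-2-en-1-yl)-3,5,7-trioxodecanoate, via acyl imidazole 8 (not isolated)
Conditions: 6, CDI (1.1 equiv), THF, rt, 2 h; added to the dilithium dianion of 7 [7 (3 equiv), LiN(iPr)2 (6 equiv), THF, 0 °C], −78 → −40 °C; AcOH quench at −78 °C
Reagents that add atoms: none
Why: Claisen-type C-acylation of a β-diketone dianion at its terminal methyl carbanion by an N-acylimidazole that has no α-hydrogen and is far more electrophilic than the neopentyl-type ester on the other arm, so the two malonate arms stay differentiated and the stereocentre is carried through unchanged.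

Step 6
Reactants: 9 2,2-diphenylethyl (2R)-2-methyl-2-(3-methylbut-2-en-1-yl)-3,5,7-trioxodecanoate
Product: 10 (4R)-2-butanoyl-3,5-dihydroxy-4-methyl-4-(3-methylbut-2-en-1-yl)cyclohexa-2,5-dien-1-one
Conditions: KOtBu (3 equiv), THF, 0 °C → rt; 1 M HCl
Reagents that add atoms: none
Why: Intramolecular Claisen (Dieckmann-type) condensation in which the carbanion between the C5 and C7 ketones attacks the ester in the only possible six-membered closure, driven by the very stable triketone enolate; the quaternary centre is retained because its two flanking carbonyls are constitutionally different (one next to the acylated carbon, one next to CH).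

Step 7
Reactants: 11 phloroglucinol (benzene-1,3,5-triol)
Product: 12 1-(2,4,6-trihydroxyphenyl)hexan-1-one
Conditions: hexanoyl chloride (1.05 equiv), AlCl3 (3.5 equiv), PhNO2/CH2Cl2, 0 → 40 °C; ice/HCl
Reagents that add atoms: hexanoyl chloride, CCCCCC(Cl)=O
Why: Friedel–Crafts acylation of the very electron-rich triol stops at mono-acylation because the first acyl group deactivates the ring.

Step 8
Reactants: 12 1-(2,4,6-trihydroxyphenyl)hexan-1-one
Product: 13 1-(2,6-dihydroxy-4-methoxyphenyl)hexan-1-one
Conditions: Me2SO4 (1.0 equiv), K2CO3 (1.0 equiv), acetone, rt → 40 °C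
Reagents that add atoms: dimethyl sulfate, COS(=O)(=O)OC
Why: Williamson O-methylation with one equivalent of base goes to the 4-OH, which is the most acidic and the only hydroxyl not engaged with the ortho ketone, and the product is C2-symmetric with two equivalent free ring positions.

Step 9
Reactants: 10 (4R)-2-butanoyl-3,5-dihydroxy-4-methyl-4-(3-methylbut-2-en-1-yl)cyclohexa-2,5-dien-1-one
Product: 14 (4R)-2-butanoyl-6-[(dimethylamino)methyl]-3,5-dihydroxy-4-methyl-4-(3-methylbut-2-en-1-yl)cyclohexa-2,5-dien-1-one
Conditions: CH2(NMe2)2 (1.2 equiv), CH2Cl2, 0 °C → rt; evaporate, use crude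
Reagents that add atoms: bis(dimethylamino)methane, CN(C)CN(C)C
Why: Mannich reaction in which the acidic enol protonates the aminal to the methyleneiminium ion, which is attacked by C6, the only unsubstituted nucleophilic ring carbon, so a single mono-aminomethyl compound results.

Step 10
Reactants: 14 (4R)-2-butanoyl-6-[(dimethylamino)methyl]-3,5-dihydroxy-4-methyl-4-(3-methylbut-2-en-1-yl)cyclohexa-2,5-dien-1-one; 13 1-(2,6-dihydroxy-4-methoxyphenyl)hexan-1-one
Product: 16 elaphopilosin B, via exo-methylene trione 15 (not isolated)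
Conditions: 13 (3 equiv), 1,4-dioxane, 80 °C, N2 sweep, 3 h; 1 M HCl wash
Reagents that add atoms: none
Why: Retro-Michael loss of dimethylamine gives the exo-methylene enetrione, which takes up ring carbon C3 of the symmetric phenol 13 in an intermolecular Michael addition followed by re-aromatisation; excess 13 suppresses homodimers and double bridging, and the remote quaternary (R)-centre is not involved.

**Compound list**

1 | 2,2,5-trimethyl-1,3-dioxane-4,6-dione | CC1C(=O)OC(C)(C)OC1=O | starting material
2 | 3-tert-butoxy-2-methyl-3-oxopropanoic acid (racemic, enolisable) | CC(C(=O)O)C(=O)OC(C)(C)C | intermediate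
3 | 1-tert-butyl 3-(2,2-diphenylethyl) 2-methylpropanedioate (racemic, enolisable) | CC(C(=O)OC(C)(C)C)C(=O)OCC(c1ccccc1)c1ccccc1 | intermediate
4 | 1-tert-butyl 3-(2,2-diphenylethyl) (2S)-2-methyl-2-(3-methylbut-2-en-1-yl)propanedioate | CC(C)(C)OC(=O)[C@@](C)(CC=C(C)C)C(=O)OCC(c1ccccc1)c1ccccc1 | intermediate
5 | 1-(2,2-diphenylethyl) 3-trimethylsilyl (2S)-2-methyl-2-(3-methylbut-2-en-1-yl)propanedioate | C[Si](C)(C)OC(=O)[C@@](C)(CC=C(C)C)C(=O)OCC(c1ccccc1)c1ccccc1 | intermediate
6 | (2R)-3-(2,2-diphenylethoxy)-2-methyl-2-(3-methylbut-2-en-1-yl)-3-oxopropanoic acid | OC(=O)[C@@](C)(CC=C(C)C)C(=O)OCC(c1ccccc1)c1ccccc1 | intermediate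
7 | heptane-2,4-dione | CCCC(=O)CC(C)=O | starting material
8 | 2,2-diphenylethyl (2R)-2-(1H-imidazole-1-carbonyl)-2,5-dimethylhex-4-enoate | O=C(n1ccnc1)[C@@](C)(CC=C(C)C)C(=O)OCC(c1ccccc1)c1ccccc1 | intermediate
9 | 2,2-diphenylethyl (2R)-2-methyl-2-(3-methylbut-2-en-1-yl)-3,5,7-trioxodecanoate | CCCC(=O)CC(=O)CC(=O)[C@@](C)(CC=C(C)C)C(=O)OCC(c1ccccc1)c1ccccc1 | intermediate
10 | (4R)-2-butanoyl-3,5-dihydroxy-4-methyl-4-(3-methylbut-2-en-1-yl)cyclohexa-2,5-dien-1-one | O=C1C=C(O)[C@@](C)(CC=C(C)C)C(O)=C1C(=O)CCC | intermediate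
11 | phloroglucinol (benzene-1,3,5-triol) | Oc1cc(O)cc(O)c1 | starting material
12 | 1-(2,4,6-trihydroxyphenyl)hexan-1-one | CCCCCC(=O)c1c(O)cc(O)cc1O | intermediate
13 | 1-(2,6-dihydroxy-4-methoxyphenyl)hexan-1-one | CCCCCC(=O)c1c(O)cc(OC)cc1O | intermediate
14 | (4R)-2-butanoyl-6-[(dimethylamino)methyl]-3,5-dihydroxy-4-methyl-4-(3-methylbut-2-en-1-yl)cyclohexa-2,5-dien-1-one | O=C1C(CN(C)C)=C(O)[C@@](C)(CC=C(C)C)C(O)=C1C(=O)CCC | intermediate
15 | (4S)-2-butanoyl-3-hydroxy-4-methyl-4-(3-methylbut-2-en-1-yl)-6-methylidenecyclohex-2-ene-1,5-dione (same spatial arrangement as 14; descriptor changes by CIP priority only) | C=C1C(=O)[C@@](C)(CC=C(C)C)C(O)=C(C(=O)CCC)C1=O | intermediate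
16 | elaphopilosin B, (R)-configured at the quaternary ring carbon | CCCCCC(=O)c1c(O)cc(OC)c(CC2=C(O)[C@@](C)(CC=C(C)C)C(O)=C(C(=O)CCC)C2=O)c1O | target

**Summary**

Total step count: 10. Longest linear sequence: 8 steps (steps 1–6, 9, 10); steps 7–8 form the two-step aromatic branch.

Three steps most likely to fail:

Step 3 (enantioselectivity or sense of induction with prenyl bromide). The fallback sets out from 1 and comes back at 6. Compound 1 is C-prenylated (prenyl bromide, K2CO3, DMF, rt) to the achiral 2,2,5-trimethyl-5-(3-methylbut-2-en-1-yl)-1,3-dioxane-4,6-dione F1. Ring opening with sodium 2,2-diphenylethoxide (NaH, 2,2-diphenylethanol, THF, 0 °C → rt) gives racemic 3-(2,2-diphenylethoxy)-2-methyl-2-(3-methylbut-2-en-1-yl)-3-oxopropanoic acid F2. This is resolved by fractional crystallisation of the 1-phenylethylammonium salt of the (2R)-acid F3; whichever amine enantiomer makes this salt the less soluble one is used. Acidification with dilute HCl returns enantiopure 6, and the route continues with step 5.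

Step 5 (dianion acylation with a hindered acyl donor; it also covers a failure of the ring closure in step 6). The fallback sets out from 11 and comes back at 10, building the ring from the aromatic series instead. Phloroglucinol 11 is butanoylated (butanoyl chloride, AlCl3, PhNO2) to 1-(2,4,6-trihydroxyphenyl)butan-1-one F4. C-Prenylation (prenyl bromide, aq. KOH, 0 °C) gives 1-[2,4,6-trihydroxy-3-(3-methylbut-2-en-1-yl)phenyl]butan-1-one F5. Dearomatising C-methylation at the prenylated carbon (MeI, NaOMe, MeOH, 0 °C → rt) gives racemic 2-butanoyl-3,5-dihydroxy-4-methyl-4-(3-methylbut-2-en-1-yl)cyclohexa-2,5-dien-1-one F6. Preparative HPLC on a cellulose tris(3,5-dimethylphenylcarbamate) phase separates the (4R)-enantiomer, which is 10; the route continues with step 9.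

Step 10 (cross-coupling against homodimer formation and methylene scrambling). The fallback sets out from 13, uses 10 directly, and comes back at 16, with the roles of the partners reversed. Compound 13 is aminomethylated with one equivalent of CH2(NMe2)2 (dioxane, rt) to 1-{3-[(dimethylamino)methyl]-2,6-dihydroxy-4-methoxyphenyl}hexan-1-one F7. Heating F7 with 10 in toluene at 100 °C expels dimethylamine to give the ortho-quinone methide 2-hexanoyl-3-hydroxy-5-methoxy-6-methylidenecyclohexa-2,4-dien-1-one F8 (not isolated). This is trapped at enol carbon C6 of 10, a much better Michael donor than any phenol ring carbon, giving 16 directly.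

**Further compounds**

F1 | step 3 | 2,2,5-trimethyl-5-(3-methylbut-2-en-1-yl)-1,3-dioxane-4,6-dione | CC(C)=CCC1(C)C(=O)OC(C)(C)OC1=O
F2 | step 3 | racemic 3-(2,2-diphenylethoxy)-2-methyl-2-(3-methylbut-2-en-1-yl)-3-oxopropanoic acid | OC(=O)C(C)(CC=C(C)C)C(=O)OCC(c1ccccc1)c1ccccc1
F3 | step 3 | 1-phenylethylammonium (2R)-3-(2,2-diphenylethoxy)-2-methyl-2-(3-methylbut-2-en-1-yl)-3-oxopropanoate (the amine, a single enantiomer, is drawn without its configuration) | CC([NH3+])c1ccccc1.[O-]C(=O)[C@@](C)(CC=C(C)C)C(=O)OCC(c1ccccc1)c1ccccc1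
F4 | step 5 | 1-(2,4,6-trihydroxyphenyl)butan-1-one | CCCC(=O)c1c(O)cc(O)cc1O
F5 | step 5 | 1-[2,4,6-trihydroxy-3-(3-methylbut-2-en-1-yl)phenyl]butan-1-one | CCCC(=O)c1c(O)cc(O)c(CC=C(C)C)c1O
F6 | step 5 | racemic 2-butanoyl-3,5-dihydroxy-4-methyl-4-(3-methylbut-2-en-1-yl)cyclohexa-2,5-dien-1-one | O=C1C=C(O)C(C)(CC=C(C)C)C(O)=C1C(=O)CCC
F7 | step 10 | 1-{3-[(dimethylamino)methyl]-2,6-dihydroxy-4-methoxyphenyl}hexan-1-one | CCCCCC(=O)c1c(O)cc(OC)c(CN(C)C)c1O
F8 | step 10 | 2-hexanoyl-3-hydroxy-5-methoxy-6-methylidenecyclohexa-2,4-dien-1-one | CCCCCC(=O)C1=C(O)C=C(OC)C(=C)C1=O
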